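Remark on the chemistry: locants C1–C15 are the germacrane locants defined under "Structural features"; TBDPS = tert-butyl(diphenyl)silyl; the (Z)-γ-alkoxyallylborane made from (−)-Ipc2BOMe (from (+)-α-pinene) is taken to give the syn (4R,5R) adduct, its antipode giving the enantiomeric syn pair.

## Structural features

The target is a furanoheliangolide-type sesquiterpene lactone; with germacrane locants, the ten-membered carbocycle C1–C10 carries a ketone at C1, the C2=C3 double bond, C15H2OH on C4, oxygen on C6 and C8, and C14H3 on C10. An ether oxygen joins C3 and C10, so that O–C3=C2–C1(=O)–C10 is a 3(2H)-furanone and the whole is an 11-oxabicyclo[6.2.1]undecane whose six-carbon bridge is C4–C9 and whose C2=C3 double bond sits at a bridgehead. An α-methylene-γ-butyrolactone (C11=C13H2, C12=O) is trans-fused at C6–C7, and C8 carries a (Z)-2-methylbut-2-enoate (angelate). The stereocentres C6 (R), C7 (S) and C8 (R) are contiguous, C4 (S) is separated from them by C5H2, and C10 (S) is a fully substituted, oxygen-bearing carbon beyond the ketone with no neighbouring stereocentre. Fragile groups are the exocyclic methylene lactone (Michael acceptor), the angelate (isomerises to the tiglate with nucleophiles or base) and the vinylogous ester, whose γ-carbon C4 is epimerisable and can lose the C15 hydroxyl by vinylogous β-elimination. The real difficulty is the strained nine-membered oxacycle (ten-membered carbocycle) spanned by the furanone, together with the remote quaternary C10, whose configuration has to be tied to the C4/C6/C7/C8 array. The key step exploits the fact that the ether oxygen, C10 and the bridge atoms C9–C8–C7 form the five-atom array of an oxonium ylide [2,3] shift: a tetrahydropyran O–C3–C4–C5–C6–C7 with a vinyl group (C8=C9) on C7 and a diazoketone chain C2–C1(=O)–C10(N2)–C14 on C3 is expanded by three atoms into the bridged bicycle. Because the six-carbon bridge can span the furanone ring only cis, the configuration of C10 is dictated by C3, a stereocentre that is erased later when C2=C3 is introduced.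

## Logic of the disconnections

30 ⇒ 29 ⇒ 27. The O15–Si bond is restored and the C2=C3 π bond is removed (C2–H and C3–H restored). The vinylogous ester makes C4 epimerisable, so it is introduced late, and an sp3 C3 is needed earlier as the relay stereocentre. The forward dehydrogenation must be regioselective (only C2 carries α-hydrogens) and mild; the desilylation must spare the methylene lactone and the angelate.

27 ⇒ 26. The C12=O bond is cut back to C12H2. The lactone is traced to a cyclic allylic ether so that its three carbons can come from an O-propargyl group. The forward oxidation must strike only C12, the one position that is both allylic and α to oxygen.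

26 ⇒ 23 + 24. The O8–acyl bond is cut. This leaves the only free hydroxyl of 23 as the acylation site. The esterification must not isomerise the Z double bond of 24.

23 ⇒ 22. The C7–C11 bond (and C13–H) is cut. The methylene tetrahydrofuran becomes a C7 radical facing an alkyne held on O6, and the radical is traced to an epoxide carbon. The forward step must break the C7–O and not the C8–O bond of the epoxide and close the trans ring fusion.

22 ⇒ 21. The two epoxide C–O bonds (C7–O, C8–O) are cut. The C7/C8 stereocentres collapse to the cis C7=C8 double bond. The forward epoxidation must occur on the face anti to the C6 oxygen.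

21 ⇒ 20 ⇒ 19 (key). The C9–C10 bond is cut while O–C7 is re-formed (retro-[2,3]), then O–C10 is cut back to a diazo carbon. The bridged bicycle with its medium ring becomes a monocyclic six-membered ether, the quaternary C10 disappears, and C7=C8 becomes a vinyl group. In one sentence: 19 is ring-expanded by three atoms through oxonium ylide 20. The forward step must let ylide formation outrun hydride migration and must give the cis alkene.

19 ⇒ 18 ⇒ 17. The C1–C10 bond is cut (acyl carbon and diazoalkane carbon). This gives a carboxylic acid; the forward acylation must be non-enolising, because C3 is β to the carbonyl.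

17 ⇒ 16 ⇒ 15 ⇒ 14. The ester O–CH3 bond, then the ring O–C3 bond (retro-oxa-Michael), then the O7–CH2OMe bond are cut. The ring opens to a chain and C3 is no longer a stereocentre that has to be set by a reagent. The forward cyclisation must equilibrate to the 2,6-cis chair.

14 ⇒ 13 ⇒ 12. The C2=C3 double bond is cut (Wittig), and the aldehyde C3–H is traced to an amide C–N bond. The forward steps must not epimerise C4.

12 ⇒ 10 + 11. The O6–C12 ether bond is cut. The alkyne arrives as a simple alkylating agent and doubles as the protecting group of O6.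

10 ⇒ 7 + 8 (through 9). The C6–C7 bond is cut. C6 and C7 and the vinyl group come from one reagent-controlled alkoxyallylboration. The aldehyde must react in preference to the amide.

7 ⇒ 6 ⇒ 5 ⇒ 4 ⇒ 3 ⇒ 1 + 2. C6=O is traced to a terminal alkene, then the O15–Si bond, the amide C–N bond, the C4–C15 bond (hydroxymethylation, which sets C4, the one stereocentre bought from the auxiliary) and the N-acyl bond are cut. All other stereocentres are then relayed or reagent-set from this point.

## Other disconnections considered

Alternative 1: Cut C6–C7 and the lactone C–O bond. The forward key step is an intramolecular Barbier-type allylation (Zn or CrCl2) of the aldehyde/allylic bromide A1, built on a finished furanone, closing the ten-membered ring and the lactone together. This is the first plan that comes to mind. It is not chosen because the ring closure has to work against the full transannular strain of the bridged ring from an open chain. In addition C10 must be set beforehand by an unrelated asymmetric step with no relay to the C4/C6/C8 centres, and C6/C7 selectivity rests only on a macrocyclic transition state. The chosen plan reaches the same ring by a three-atom expansion of a six-membered ring and derives C10 from C3.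

Alternative 2: Cut the transannular O–C3 bond. A ten-membered carbocyclic hydroxy-1,3-diketone A2 would be made first and the oxygen bridge stitched across by transannular cyclodehydration. This postpones rather than solves the hard ring: A2 still needs an unassisted ten-membered carbocyclisation. Its β-diketone is open to retro-Claisen cleavage and to transannular aldol reactions, and the tertiary carbinol C10 must be set separately. It would cost more steps for no gain in control.

Alternative 3: Cut C9–C10. The forward step is an intramolecular C-alkylation of the 3-oxidofuran (furanone enolate) derived from iodide A3, forming the quaternary centre and the medium ring together. The enolate is ambident (O- against C-alkylation), and the iodide is β to an acyloxy group and prone to elimination. The planar furanolate must be bridged by six atoms in the transition state, nothing but ring strain selects the face at C10, and the complete methylene lactone and angelate would have to survive strong base. In the chosen plan C10 is fixed mechanically by C3 under neutral conditions.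

Key step: step 13

## Steps

Step 1
Reactants: 1 (R)-4-benzyloxazolidin-2-one; 2 pent-4-enoyl chloride
Product: 3 (R)-4-benzyl-3-(pent-4-enoyl)oxazolidin-2-one
Conditions: n-BuLi, THF, −78 °C; then 2, −78 to 0 °C
Reagents that add atoms: none
Why: N-acylation of the lithiated Evans auxiliary; no stereocentre is formed.

Step 2
Reactants: 3 (R)-4-benzyl-3-(pent-4-enoyl)oxazolidin-2-one
Product: 4 (R)-4-benzyl-3-[(2S)-2-(hydroxymethyl)pent-4-enoyl]oxazolidin-2-one
Conditions: TiCl4, i-Pr2NEt, CH2Cl2, 0 °C; then 1,3,5-trioxane, TiCl4, 0 °C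
Reagents that add atoms: 1,3,5-trioxane (C1OCOCO1)
Why: Evans titanium-enolate hydroxymethylation (aldol addition to formaldehyde released from trioxane). The chelated Z-enolate is attacked on the face opposite the benzyl group, which sets C4 (2S in 4).

Step 3
Reactants: 4 (R)-4-benzyl-3-[(2S)-2-(hydroxymethyl)pent-4-enoyl]oxazolidin-2-one
Product: 5 (2S)-2-(hydroxymethyl)-N-methoxy-N-methylpent-4-enamide
Conditions: MeNHOMe·HCl, AlMe3, CH2Cl2, 0 °C to rt; dilute HCl work-up
Reagents that add atoms: N,O-dimethylhydroxylamine hydrochloride (CNOC.Cl)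
Why: Weinreb transamination of the imide with the aluminium amide, assisted by the free β-hydroxyl; the auxiliary is recovered and the α-centre is untouched.

Step 4
Reactants: 5 (2S)-2-(hydroxymethyl)-N-methoxy-N-methylpent-4-enamide
Product: 6 (2S)-2-{[tert-butyl(diphenyl)silyl]oxymethyl}-N-methoxy-N-methylpent-4-enamide
Conditions: TBDPSCl, imidazole, DMF, rt
Reagents that add atoms: tert-butyl(chloro)diphenylsilane (CC(C)(C)[Si](Cl)(c1ccccc1)c1ccccc1)
Why: Silylation of the primary alcohol; TBDPS is chosen because it survives the later acid, base, radical and chromium steps.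

Step 5
Reactants: 6 (2S)-2-{[tert-butyl(diphenyl)silyl]oxymethyl}-N-methoxy-N-methylpent-4-enamide
Product: 7 (2S)-2-{[tert-butyl(diphenyl)silyl]oxymethyl}-N-methoxy-N-methyl-4-oxobutanamide
Conditions: O3, CH2Cl2/MeOH, −78 °C; then PPh3, −78 °C to rt
Reagents that add atoms: ozone ([O-][O+]=O)
Why: Ozonolysis of the terminal alkene with reductive work-up gives the C6 aldehyde; the amide and silyl ether are inert.

Step 6
Reactants: 7 (2S)-2-{[tert-butyl(diphenyl)silyl]oxymethyl}-N-methoxy-N-methyl-4-oxobutanamide; 8 allyl methoxymethyl ether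
Product: 10 (2S,4R,5R)-2-{[tert-butyl(diphenyl)silyl]oxymethyl}-4-hydroxy-N-methoxy-5-(methoxymethoxy)-N-methylhept-6-enamide, via alkoxyallylborane 9 (not isolated)
Conditions: 8, s-BuLi, THF, −78 °C; (−)-Ipc2BOMe; BF3·OEt2; then 7, −78 °C; NaOAc (aq), H2O2, 0 °C to rt
Reagents that add atoms: (−)-B-methoxydiisopinocampheylborane (COB([C@@H]1C[C@@H]2C[C@H]([C@H]1C)C2(C)C)[C@@H]1C[C@@H]2C[C@H]([C@H]1C)C2(C)C; atoms kept only in 9)
Why: Brown alkoxyallylboration: the (Z)-γ-alkoxyallylborane reacts through a chair transition state to give the syn 4-hydroxy-5-alkoxy adduct, and the isopinocampheyl groups set C6 and C7 (4R,5R) by reagent control over the remote C4 centre. The aldehyde reacts and the Weinreb amide does not; 10 is used at once to avoid lactonisation.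

Step 7
Reactants: 10 (2S,4R,5R)-2-{[tert-butyl(diphenyl)silyl]oxymethyl}-4-hydroxy-N-methoxy-5-(methoxymethoxy)-N-methylhept-6-enamide; 11 propargyl bromide
Product: 12 (2S,4R,5R)-2-{[tert-butyl(diphenyl)silyl]oxymethyl}-N-methoxy-5-(methoxymethoxy)-N-methyl-4-(prop-2-yn-1-yloxy)hept-6-enamide
Conditions: NaH, n-Bu4NI (cat.), THF/DMF, 0 °C
Reagents that add atoms: none
Why: Williamson etherification of the C6 alkoxide; O-alkylation by the reactive propargylic bromide is faster than attack of the alkoxide on the amide, whose amide anion is a poor leaving group. The propargyl group protects O6 and later supplies C11–C13.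

Step 8
Reactants: 12 (2S,4R,5R)-2-{[tert-butyl(diphenyl)silyl]oxymethyl}-N-methoxy-5-(methoxymethoxy)-N-methyl-4-(prop-2-yn-1-yloxy)hept-6-enamide
Product: 13 (2S,4R,5R)-2-{[tert-butyl(diphenyl)silyl]oxymethyl}-5-(methoxymethoxy)-4-(prop-2-yn-1-yloxy)hept-6-enal
Conditions: i-Bu2AlH, THF, −78 °C; aqueous Rochelle salt
Reagents that add atoms: none
Why: Reduction of the Weinreb amide stops at the aldehyde through the chelated tetrahedral intermediate; 13 is used crude to avoid epimerisation at C4.

Step 9
Reactants: 13 (2S,4R,5R)-2-{[tert-butyl(diphenyl)silyl]oxymethyl}-5-(methoxymethoxy)-4-(prop-2-yn-1-yloxy)hept-6-enal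
Product: 14 methyl (2E,4R,6R,7R)-4-{[tert-butyl(diphenyl)silyl]oxymethyl}-7-(methoxymethoxy)-6-(prop-2-yn-1-yloxy)nona-2,8-dienoate
Conditions: Ph3P=CHCO2Me, CH2Cl2, rt
Reagents that add atoms: methyl (triphenylphosphoranylidene)acetate (COC(=O)C=P(c1ccccc1)(c1ccccc1)c1ccccc1)
Why: Wittig olefination with a stabilised ylide gives the (E)-enoate under neutral conditions, which protects the α-stereocentre.

Step 10
Reactants: 14 methyl (2E,4R,6R,7R)-4-{[tert-butyl(diphenyl)silyl]oxymethyl}-7-(methoxymethoxy)-6-(prop-2-yn-1-yloxy)nona-2,8-dienoate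
Product: 16 methyl 2-[(2S,3S,5R,6R)-3-{[tert-butyl(diphenyl)silyl]oxymethyl}-5-(prop-2-yn-1-yloxy)-6-vinyltetrahydro-2H-pyran-2-yl]acetate, via hydroxy enoate 15 (not isolated)
Conditions: HCl (conc., cat.), MeOH, 40 °C; concentrate; then t-BuOK (0.2 equiv), THF, 0 °C to rt
Reagents that add atoms: none
Why: Acetal methanolysis frees the C7 hydroxyl, and base-catalysed 6-exo-trig oxa-Michael addition under equilibrating conditions closes the tetrahydropyran. The thermodynamic 2,6-cis chair has the vinyl, acetate and silyloxymethyl groups equatorial (only the propargyloxy group axial), which fixes C3 as S.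

Step 11
Reactants: 16 methyl 2-[(2S,3S,5R,6R)-3-{[tert-butyl(diphenyl)silyl]oxymethyl}-5-(prop-2-yn-1-yloxy)-6-vinyltetrahydro-2H-pyran-2-yl]acetate
Product: 17 2-[(2S,3S,5R,6R)-3-{[tert-butyl(diphenyl)silyl]oxymethyl}-5-(prop-2-yn-1-yloxy)-6-vinyltetrahydro-2H-pyran-2-yl]acetic acid
Conditions: LiOH, THF/MeOH/H2O, rt; then 1 M HCl to pH 3
Reagents that add atoms: lithium hydroxide ([Li+].[OH-])
Why: Saponification of the methyl ester; any retro-Michael/Michael equilibration under these conditions returns the same thermodynamic 2,6-cis ring.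

Step 12
Reactants: 17 2-[(2S,3S,5R,6R)-3-{[tert-butyl(diphenyl)silyl]oxymethyl}-5-(prop-2-yn-1-yloxy)-6-vinyltetrahydro-2H-pyran-2-yl]acetic acid
Product: 19 3-diazo-1-[(2S,3S,5R,6R)-3-{[tert-butyl(diphenyl)silyl]oxymethyl}-5-(prop-2-yn-1-yloxy)-6-vinyltetrahydro-2H-pyran-2-yl]butan-2-one, via mixed carbonic anhydride 18 (not isolated)
Conditions: i-BuOCOCl, Et3N, THF, −20 °C; then CH3CHN2 in Et2O, −20 °C to rt
Reagents that add atoms: isobutyl chloroformate (CC(C)COC(Cl)=O; atoms kept only in 18); diazoethane (CC=[N+]=[N-])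
Why: Acylation of diazoethane by the mixed anhydride (Arndt–Eistert-type diazoketone synthesis) gives the methyl-substituted diazoketone; the departing isobutyl carbonate takes up the proton. The weakly basic, non-enolising conditions avoid retro-oxa-Michael opening at C3.

Step 13
Reactants: 19 3-diazo-1-[(2S,3S,5R,6R)-3-{[tert-butyl(diphenyl)silyl]oxymethyl}-5-(prop-2-yn-1-yloxy)-6-vinyltetrahydro-2H-pyran-2-yl]butan-2-one
Product: 21 (1S,2S,4R,5Z,8S)-2-{[tert-butyl(diphenyl)silyl]oxymethyl}-8-methyl-4-(prop-2-yn-1-yloxy)-11-oxabicyclo[6.2.1]undec-5-en-9-one, via oxonium ylide 20 (not isolated)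
Conditions: Cu(CF3COCHCOCF3)2 (Cu(hfacac)2, 5 mol %), CH2Cl2, reflux, slow addition of 19
Reagents that add atoms: none
Why: The copper carbenoid formed from 19 with loss of N2 is attacked by a lone pair of the tetrahydropyran oxygen five atoms away to give the bicyclic oxonium ylide 20 (free or copper-bound), which undergoes a concerted suprafacial [2,3]-sigmatropic shift through a five-membered envelope transition state: C10 bonds to the vinyl terminus C9 while the ring O–C7 bond breaks and C7=C8 forms. The closest known reaction type is the catalytic oxonium ylide formation and [2,3] rearrangement of 2-vinyltetrahydropyranyl diazoketones, which gives 11-oxabicyclo[6.2.1]undec-5-en-9-ones. The dihydrofuranone ring is closed by O–C10 bond formation (five-membered ylide, the fastest mode for an ether oxygen and a carbenoid), and the nine-membered oxacycle and ten-membered carbocycle arise by three-atom ring expansion of the six-membered ring, so no medium ring is closed from an open chain. C10 is the only new stereocentre: because the six-carbon bridge can span the five-membered ring only cis, C9 must enter on the face of C10 that matches C4 at C3, so (S)-C3 dictates (S)-C10 whatever the catalyst. The step needs ylide formation to outrun 1,2-hydride migration from the methyl group, carbenoid C–H insertion and cyclopropanation; the five-atom tether to a basic ether oxygen, the electrophilic hexafluoroacetylacetonate-ligated copper carbenoid, the low carbenoid concentration under slow addition and the fact that a methyl group is the poorest hydride donor among alkyl groups are expected to secure this. The Z geometry of C7=C8 is expected to predominate under copper catalysis because the E alkene is strained in the nine-membered ring, and any E isomer can be converted to Z by reversible thiyl radical addition before step 14.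

Step 14
Reactants: 21 (1S,2S,4R,5Z,8S)-2-{[tert-butyl(diphenyl)silyl]oxymethyl}-8-methyl-4-(prop-2-yn-1-yloxy)-11-oxabicyclo[6.2.1]undec-5-en-9-one
Product: 22 (1S,2S,4R,5R,6R,8S)-2-{[tert-butyl(diphenyl)silyl]oxymethyl}-5,6-epoxy-8-methyl-4-(prop-2-yn-1-yloxy)-11-oxabicyclo[6.2.1]undecan-9-one (cis-epoxide with its oxygen anti to the C4 propargyloxy group; germacrane C7/C8)
Conditions: dimethyldioxirane, acetone, 0 °C
Reagents that add atoms: dimethyldioxirane (CC1(C)OO1)
Why: Prilezhaev-type epoxidation by a dioxirane, which does not cause Baeyer–Villiger oxidation of the α-alkoxy ketone and leaves the alkyne alone. Attack is expected on the peripheral face anti to the pseudo-equatorial C6 ether oxygen, as for medium-ring cis-allylic ethers, which sets C8 (R).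

Step 15
Reactants: 22 the (5R,6R)-epoxide of step 14
Product: 23 (3S,4S,6R,7R,8R,10S)-15-{[tert-butyl(diphenyl)silyl]oxy}-8-hydroxy-3,10:6,12-diepoxygermacr-11(13)-en-1-one
Conditions: Cp2TiCl2 (0.2 equiv), Mn dust, 2,4,6-collidine·HCl, THF, rt
Reagents that add atoms: none
Why: Titanocene-mediated reductive epoxide opening and 5-exo-dig radical cyclisation (Nugent–RajanBabu reaction, catalytic variant): trivalent titanium is expected to break the C7–O bond, leaving the bulky titanoxy group on the less hindered C8. The C7 radical adds to the alkyne held on O6, and the vinyl radical is reduced and protonated to the exocyclic methylene; the aliphatic ketone is inert. C8 keeps the epoxide configuration, and the trans ring fusion at C7 is expected because the ten-membered ring keeps C5–C6–C7–C8 extended and the titanoxy group turns away from the incoming alkyne.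

Step 16
Reactants: 23 (3S,4S,6R,7R,8R,10S)-15-{[tert-butyl(diphenyl)silyl]oxy}-8-hydroxy-3,10:6,12-diepoxygermacr-11(13)-en-1-one; 24 angelic acid
Product: 26 (3S,4S,6R,7S,8R,10S)-15-{[tert-butyl(diphenyl)silyl]oxy}-8-[(Z)-2-methylbut-2-enoyloxy]-3,10:6,12-diepoxygermacr-11(13)-en-1-one, via angelic mixed anhydride 25 (not isolated)
Conditions: 24, 2,4,6-trichlorobenzoyl chloride, Et3N, toluene, rt; then 23, toluene, 80 °C
Reagents that add atoms: 2,4,6-trichlorobenzoyl chloride (O=C(Cl)c1c(Cl)cc(Cl)cc1Cl; atoms kept only in 25)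
Why: Yamaguchi esterification with the preformed mixed anhydride and no nucleophilic catalyst, the usual way to avoid Z to E isomerisation of angelates; C8 is acylated with retention.

Step 17
Reactants: 26 (3S,4S,6R,7S,8R,10S)-15-{[tert-butyl(diphenyl)silyl]oxy}-8-[(Z)-2-methylbut-2-enoyloxy]-3,10:6,12-diepoxygermacr-11(13)-en-1-one
Product: 27 (3S,4S,6R,7S,8R,10S)-15-{[tert-butyl(diphenyl)silyl]oxy}-8-[(Z)-2-methylbut-2-enoyloxy]-3,10-epoxy-1-oxogermacr-11(13)-en-12,6-olide
Conditions: CrO3·2C5H5N (excess), CH2Cl2, rt
Reagents that add atoms: chromium trioxide (O=[Cr](=O)=O)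
Why: Allylic oxidation by hexavalent chromium (Collins reagent) at C12, the only C–H position that is both allylic and α to an ether oxygen, converts the 3-methylenetetrahydrofuran into the α-methylene-γ-butyrolactone, a known change for this ring type; no stereocentre is touched.

Step 18
Reactants: 27 (3S,4S,6R,7S,8R,10S)-15-{[tert-butyl(diphenyl)silyl]oxy}-8-[(Z)-2-methylbut-2-enoyloxy]-3,10-epoxy-1-oxogermacr-11(13)-en-12,6-olide
Product: 29 (4S,6R,7S,8R,10S)-15-{[tert-butyl(diphenyl)silyl]oxy}-8-[(Z)-2-methylbut-2-enoyloxy]-3,10-epoxy-1-oxogermacra-2,11(13)-dien-12,6-olide, via silyl enol ether 28 (not isolated)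
Conditions: Me3SiOTf, Et3N, CH2Cl2, 0 °C; then Pd(OAc)2 (1.1 equiv), MeCN, rt
Reagents that add atoms: trimethylsilyl trifluoromethanesulfonate (C[Si](C)(C)OS(=O)(=O)C(F)(F)F; atoms kept only in 28)
Why: Soft enolisation can occur only towards C2 (C10 is quaternary), and Saegusa–Ito oxidation of 28 by divalent palladium (palladation at C2 on the exo face, syn β-hydride elimination of the exo C3–H) gives the vinylogous ester. The C3 stereocentre, having relayed its configuration to C10, is removed here.

Step 19
Reactants: 29 (4S,6R,7S,8R,10S)-15-{[tert-butyl(diphenyl)silyl]oxy}-8-[(Z)-2-methylbut-2-enoyloxy]-3,10-epoxy-1-oxogermacra-2,11(13)-dien-12,6-olide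
Product: 30 (4S,6R,7S,8R,10S)-15-hydroxy-8-[(Z)-2-methylbut-2-enoyloxy]-3,10-epoxy-1-oxogermacra-2,11(13)-dien-12,6-olide (CNP0108636.1)
Conditions: HF·pyridine, pyridine/THF, 0 °C to rt
Reagents that add atoms: none
Why: Fluoride cleavage of the silyl ether under buffered, mildly acidic conditions that should leave the angelate, the methylene lactone and the epimerisable C4 centre untouched.

## Compound list

1 | (R)-4-benzyloxazolidin-2-one | O=C1N[C@H](Cc2ccccc2)CO1 | starting material
2 | pent-4-enoyl chloride | C=CCCC(Cl)=O | starting material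
3 | (R)-4-benzyl-3-(pent-4-enoyl)oxazolidin-2-one | C=CCCC(=O)N1[C@H](Cc2ccccc2)COC1=O | intermediate
4 | (R)-4-benzyl-3-[(2S)-2-(hydroxymethyl)pent-4-enoyl]oxazolidin-2-one | C=CC[C@@H](CO)C(=O)N1[C@H](Cc2ccccc2)COC1=O | intermediate
5 | (2S)-2-(hydroxymethyl)-N-methoxy-N-methylpent-4-enamide | C=CC[C@@H](CO)C(=O)N(C)OC | intermediate
6 | (2S)-2-{[tert-butyl(diphenyl)silyl]oxymethyl}-N-methoxy-N-methylpent-4-enamide | C=CC[C@@H](CO[Si](c1ccccc1)(c1ccccc1)C(C)(C)C)C(=O)N(C)OC | intermediate
7 | (2S)-2-{[tert-butyl(diphenyl)silyl]oxymethyl}-N-methoxy-N-methyl-4-oxobutanamide | O=CC[C@@H](CO[Si](c1ccccc1)(c1ccccc1)C(C)(C)C)C(=O)N(C)OC | intermediate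
8 | allyl methoxymethyl ether | C=CCOCOC | starting material
9 | (Z)-[3-(methoxymethoxy)allyl]diisopinocampheylborane (from (+)-α-pinene; not isolated) | COCO/C=C\CB([C@@H]1C[C@@H]2C[C@H]([C@H]1C)C2(C)C)[C@@H]1C[C@@H]2C[C@H]([C@H]1C)C2(C)C | intermediate
10 | (2S,4R,5R)-2-{[tert-butyl(diphenyl)silyl]oxymethyl}-4-hydroxy-N-methoxy-5-(methoxymethoxy)-N-methylhept-6-enamide | C=C[C@@H](OCOC)[C@H](O)C[C@@H](CO[Si](c1ccccc1)(c1ccccc1)C(C)(C)C)C(=O)N(C)OC | intermediate
11 | propargyl bromide | C#CCBr | starting material
12 | (2S,4R,5R)-2-{[tert-butyl(diphenyl)silyl]oxymethyl}-N-methoxy-5-(methoxymethoxy)-N-methyl-4-(prop-2-yn-1-yloxy)hept-6-enamide | C=C[C@@H](OCOC)[C@H](OCC#C)C[C@@H](CO[Si](c1ccccc1)(c1ccccc1)C(C)(C)C)C(=O)N(C)OC | intermediate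
13 | (2S,4R,5R)-2-{[tert-butyl(diphenyl)silyl]oxymethyl}-5-(methoxymethoxy)-4-(prop-2-yn-1-yloxy)hept-6-enal | C=C[C@@H](OCOC)[C@H](OCC#C)C[C@@H](CO[Si](c1ccccc1)(c1ccccc1)C(C)(C)C)C=O | intermediate
14 | methyl (2E,4R,6R,7R)-4-{[tert-butyl(diphenyl)silyl]oxymethyl}-7-(methoxymethoxy)-6-(prop-2-yn-1-yloxy)nona-2,8-dienoate | C=C[C@@H](OCOC)[C@H](OCC#C)C[C@@H](CO[Si](c1ccccc1)(c1ccccc1)C(C)(C)C)/C=C/C(=O)OC | intermediate
15 | methyl (2E,4R,6R,7R)-4-{[tert-butyl(diphenyl)silyl]oxymethyl}-7-hydroxy-6-(prop-2-yn-1-yloxy)nona-2,8-dienoate (not isolated) | C=C[C@@H](O)[C@H](OCC#C)C[C@@H](CO[Si](c1ccccc1)(c1ccccc1)C(C)(C)C)/C=C/C(=O)OC | intermediate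
16 | methyl 2-[(2S,3S,5R,6R)-3-{[tert-butyl(diphenyl)silyl]oxymethyl}-5-(prop-2-yn-1-yloxy)-6-vinyltetrahydro-2H-pyran-2-yl]acetate | COC(=O)C[C@@H]1O[C@H](C=C)[C@H](OCC#C)C[C@H]1CO[Si](c1ccccc1)(c1ccccc1)C(C)(C)C | intermediate
17 | 2-[(2S,3S,5R,6R)-3-{[tert-butyl(diphenyl)silyl]oxymethyl}-5-(prop-2-yn-1-yloxy)-6-vinyltetrahydro-2H-pyran-2-yl]acetic acid | OC(=O)C[C@@H]1O[C@H](C=C)[C@H](OCC#C)C[C@H]1CO[Si](c1ccccc1)(c1ccccc1)C(C)(C)C | intermediate
18 | isobutyl carbonic anhydride of 17 (not isolated) | CC(C)COC(=O)OC(=O)C[C@@H]1O[C@H](C=C)[C@H](OCC#C)C[C@H]1CO[Si](c1ccccc1)(c1ccccc1)C(C)(C)C | intermediate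
19 | 3-diazo-1-[(2S,3S,5R,6R)-3-{[tert-butyl(diphenyl)silyl]oxymethyl}-5-(prop-2-yn-1-yloxy)-6-vinyltetrahydro-2H-pyran-2-yl]butan-2-one | CC(=[N+]=[N-])C(=O)C[C@@H]1O[C@H](C=C)[C@H](OCC#C)C[C@H]1CO[Si](c1ccccc1)(c1ccccc1)C(C)(C)C | intermediate
20 | bicyclic oxonium ylide: tetrahydropyran oxygen bonded to the former diazo carbon, five-membered ring O–C3–C2–C1(=O)–C10 (not isolated) | C[C-]1C(=O)C[C@H]2[C@H](CO[Si](c3ccccc3)(c3ccccc3)C(C)(C)C)C[C@@H](OCC#C)[C@@H](C=C)[O+]12 | intermediate
21 | (1S,2S,4R,5Z,8S)-2-{[tert-butyl(diphenyl)silyl]oxymethyl}-8-methyl-4-(prop-2-yn-1-yloxy)-11-oxabicyclo[6.2.1]undec-5-en-9-one | C#CCO[C@@H]1C[C@@H](CO[Si](c2ccccc2)(c2ccccc2)C(C)(C)C)[C@@H]2CC(=O)[C@](C)(C/C=C\1)O2 | intermediate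
22 | (1S,2S,4R,5R,6R,8S)-2-{[tert-butyl(diphenyl)silyl]oxymethyl}-5,6-epoxy-8-methyl-4-(prop-2-yn-1-yloxy)-11-oxabicyclo[6.2.1]undecan-9-one (cis-epoxide, oxygen anti to the propargyloxy group) | C#CCO[C@@H]1C[C@@H](CO[Si](c2ccccc2)(c2ccccc2)C(C)(C)C)[C@@H]2CC(=O)[C@](C)(C[C@@H](O3)[C@@H]31)O2 | intermediate
23 | (3S,4S,6R,7R,8R,10S)-15-{[tert-butyl(diphenyl)silyl]oxy}-8-hydroxy-3,10:6,12-diepoxygermacr-11(13)-en-1-one | C=C1CO[C@@H]2C[C@@H](CO[Si](c3ccccc3)(c3ccccc3)C(C)(C)C)[C@@H]3CC(=O)[C@](C)(C[C@@H](O)[C@@H]12)O3 | intermediate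
24 | angelic acid [(Z)-2-methylbut-2-enoic acid] | C/C=C(/C)C(=O)O | starting material
25 | (Z)-2-methylbut-2-enoic 2,4,6-trichlorobenzoic anhydride (not isolated) | C/C=C(/C)C(=O)OC(=O)c1c(Cl)cc(Cl)cc1Cl | intermediate
26 | (3S,4S,6R,7S,8R,10S)-15-{[tert-butyl(diphenyl)silyl]oxy}-8-[(Z)-2-methylbut-2-enoyloxy]-3,10:6,12-diepoxygermacr-11(13)-en-1-one | C=C1CO[C@@H]2C[C@@H](CO[Si](c3ccccc3)(c3ccccc3)C(C)(C)C)[C@@H]3CC(=O)[C@](C)(C[C@@H](OC(=O)/C(C)=C\C)[C@@H]12)O3 | intermediate
27 | (3S,4S,6R,7S,8R,10S)-15-{[tert-butyl(diphenyl)silyl]oxy}-8-[(Z)-2-methylbut-2-enoyloxy]-3,10-epoxy-1-oxogermacr-11(13)-en-12,6-olide | C=C1C(=O)O[C@@H]2C[C@@H](CO[Si](c3ccccc3)(c3ccccc3)C(C)(C)C)[C@@H]3CC(=O)[C@](C)(C[C@@H](OC(=O)/C(C)=C\C)[C@@H]12)O3 | intermediate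
28 | 1-(trimethylsilyloxy)-1-ene (C1=C2 silyl enol ether) of 27 (not isolated) | C=C1C(=O)O[C@@H]2C[C@@H](CO[Si](c3ccccc3)(c3ccccc3)C(C)(C)C)[C@@H]3C=C(O[Si](C)(C)C)[C@](C)(C[C@@H](OC(=O)/C(C)=C\C)[C@@H]12)O3 | intermediate
29 | (4S,6R,7S,8R,10S)-15-{[tert-butyl(diphenyl)silyl]oxy}-8-[(Z)-2-methylbut-2-enoyloxy]-3,10-epoxy-1-oxogermacra-2,11(13)-dien-12,6-olide | C=C1C(=O)O[C@@H]2C[C@@H](CO[Si](c3ccccc3)(c3ccccc3)C(C)(C)C)C3=CC(=O)[C@](C)(C[C@@H](OC(=O)/C(C)=C\C)[C@@H]12)O3 | intermediate
30 | (4S,6R,7S,8R,10S)-15-hydroxy-8-[(Z)-2-methylbut-2-enoyloxy]-3,10-epoxy-1-oxogermacra-2,11(13)-dien-12,6-olide (CNP0108636.1) | C=C1C(=O)O[C@@H]2C[C@@H](CO)C3=CC(=O)[C@](C)(C[C@@H](OC(=O)/C(C)=C\C)[C@@H]12)O3 | target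

## Step count and least certain steps

Total step count: 19. Longest linear sequence: 19 steps (1 and 2 to 30); the route is fully linear, with 8, 11 and 24 entering as single reagent-like building blocks.

Step 13 (key step). The most likely failure is 1,2-hydride migration from the methyl group of the carbenoid (giving an enone) or C–H insertion competing with ylide formation. A second concern is poor control of the C7=C8 geometry; an E isomer can be equilibrated to Z by thiyl radical addition–elimination, and either geometry can in principle be carried on because C7 becomes a radical centre. Fallback: the quaternary centre would be made after the ring expansion, not in it. Acid 17 is converted through the same mixed anhydride with diazomethane into the terminal diazoketone F1. Copper-catalysed ring expansion of F1, the literal known substrate type, gives the C10-unsubstituted bicyclic ketone F2. Thermodynamic silylation (Me3SiCl, Et3N, NaI, MeCN) gives the more substituted C1=C10 silyl enol ether F3, and MeLi followed by MeI methylates the regiodefined lithium enolate. Only exo attack keeps the six-carbon bridge cis, so the methylation returns to 21 with the same C10 configuration.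

Step 14. The risk is poor or reversed facial selectivity in the epoxidation, since no directing group is present and the outcome rests on the ring conformation. Fallback: the diastereomeric epoxide F4 would be carried through the same titanocene cyclisation to the 8-epi alcohol F5. F5 is then esterified with inversion at C8 (Mitsunobu reaction with angelic acid 24, PPh3, diisopropyl azodicarboxylate), rejoining the route at 26.

Step 15. The risks are homolysis of the wrong epoxide C–O bond (a C8 radical leads to deoxygenation back to the alkene or to six-membered ring closure), transannular opening of the epoxide by the Lewis-acidic medium, and incomplete control of the ring fusion at C7. Fallback: the C7 radical is made by a polar route. Alkene 21 with N-bromosuccinimide in aqueous THF gives the trans-bromohydrin F6, because water opens the bromonium ion at C8, remote from the inductively deactivating C6 oxygen. Bu3SnH with azobisisobutyronitrile in benzene then effects the 5-exo-dig cyclisation from a radical that can only be at C7. Anti addition puts the C8 hydroxyl on the face opposite to that reached through the epoxide, so the product is the 8-epi alcohol F5, and Mitsunobu esterification with 24 returns to 26. If instead the electrophile prefers the other face of 21, this same sequence gives 23 directly.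

Step 17. The risk is poor chemoselectivity of the chromium oxidation on a late intermediate (allylic transposition at C7, attack at the angelate methyl groups or at C3–H, over-oxidation). Fallback: the oxidation is split into two mild stages through the lactol. SeO2 with t-BuOOH in CH2Cl2 hydroxylates the α-oxygenated allylic methylene of 26 (the reactivity used to cleave allyl ethers) to give the lactol F7 as an anomeric mixture. Ag2CO3 on Celite (Fétizon oxidation) then converts F7 into 27.

## Further compounds

F1 | step 13 | 1-diazo-3-[(2S,3S,5R,6R)-3-{[tert-butyl(diphenyl)silyl]oxymethyl}-5-(prop-2-yn-1-yloxy)-6-vinyltetrahydro-2H-pyran-2-yl]propan-2-one | [N-]=[N+]=CC(=O)C[C@@H]1O[C@H](C=C)[C@H](OCC#C)C[C@H]1CO[Si](c1ccccc1)(c1ccccc1)C(C)(C)C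
F2 | step 13 | (1S,2S,4R,5Z,8S)-2-{[tert-butyl(diphenyl)silyl]oxymethyl}-4-(prop-2-yn-1-yloxy)-11-oxabicyclo[6.2.1]undec-5-en-9-one (8-demethyl analogue of 21) | C#CCO[C@@H]1C[C@@H](CO[Si](c2ccccc2)(c2ccccc2)C(C)(C)C)[C@@H]2CC(=O)[C@H](C/C=C\1)O2
F3 | step 13 | 9-(trimethylsilyloxy)-11-oxabicyclo[6.2.1]undeca-5,8-diene derived from F2 (C1=C10 silyl enol ether in germacrane locants) | C#CCO[C@@H]1C[C@@H](CO[Si](c2ccccc2)(c2ccccc2)C(C)(C)C)[C@@H]2CC(O[Si](C)(C)C)=C(C/C=C\1)O2
F4 | step 14 | diastereomeric cis-epoxide of 21 (epoxide oxygen syn to the propargyloxy group) | C#CCO[C@@H]1C[C@@H](CO[Si](c2ccccc2)(c2ccccc2)C(C)(C)C)[C@@H]2CC(=O)[C@](C)(C[C@H](O3)[C@H]31)O2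
F5 | step 14 | 8-epimer of 23 (C8 hydroxyl inverted) | C=C1CO[C@@H]2C[C@@H](CO[Si](c3ccccc3)(c3ccccc3)C(C)(C)C)[C@@H]3CC(=O)[C@](C)(C[C@H](O)[C@@H]12)O3
F6 | step 15 | trans-bromohydrin of 21 (bromine on germacrane C7, hydroxyl on C8) | C#CCO[C@@H]1C[C@@H](CO[Si](c2ccccc2)(c2ccccc2)C(C)(C)C)[C@@H]2CC(=O)[C@](C)(C[C@H](O)[C@H]1Br)O2
F7 | step 17 | C12 lactol of 26 (12-hydroxy-6,12-epoxide, anomeric mixture) | C=C1C(O)O[C@@H]2C[C@@H](CO[Si](c3ccccc3)(c3ccccc3)C(C)(C)C)[C@@H]3CC(=O)[C@](C)(C[C@@H](OC(=O)/C(C)=C\C)[C@@H]12)O3
A1 | alternative 1 | methyl (2Z,4R)-2-(bromomethyl)-4-[(tert-butyldimethylsilyl)oxy]-5-[(2S)-5-[(2S)-1-{[tert-butyl(diphenyl)silyl]oxy}-4-oxobutan-2-yl]-2-methyl-3-oxo-2,3-dihydrofuran-2-yl]pent-2-enoate | COC(=O)/C(CBr)=C/[C@H](O[Si](C)(C)C(C)(C)C)C[C@]1(C)OC(=CC1=O)[C@@H](CC=O)CO[Si](c1ccccc1)(c1ccccc1)C(C)(C)C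
A2 | alternative 2 | (4S,6R,7S,8R,10S)-15-{[tert-butyl(diphenyl)silyl]oxy}-10-hydroxy-8-[(Z)-2-methylbut-2-enoyloxy]-1,3-dioxogermacr-11(13)-en-12,6-olide | C=C1C(=O)O[C@@H]2C[C@@H](CO[Si](c3ccccc3)(c3ccccc3)C(C)(C)C)C(=O)CC(=O)[C@@](C)(O)C[C@@H](OC(=O)/C(C)=C\C)[C@@H]12
A3 | alternative 3 | (1S)-2-iodo-1-[(2R,3S)-2-[(2S)-3-{[tert-butyl(diphenyl)silyl]oxy}-2-(5-methyl-4-oxo-4,5-dihydrofuran-2-yl)propyl]-4-methylidene-5-oxotetrahydrofuran-3-yl]ethyl (Z)-2-methylbut-2-enoate (seco-C9/C10 iodide; C10 unassigned) | C=C1C(=O)O[C@H](C[C@@H](CO[Si](c2ccccc2)(c2ccccc2)C(C)(C)C)C2=CC(=O)C(C)O2)[C@H]1[C@@H](CI)OC(=O)/C(C)=C\C
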